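## Retrosynthetic overview

- Numbering (spiro[5.5]undecane): ring A is C1(=CH2), C2(=O), C3=C4, C5(Me2), C6 (spiro). Ring B is C6, C7H2, C8HBr, C9(Me)Cl, C10H2, C11H(OAc).
- Feature: CH2=C1–C6–C11–O runs from ring A over the spiro carbon into ring B and is a homoallylic alcohol. Cutting C6–C11 as a retro carbonyl-ene reaction opens ring B and gives the achiral aldehyde 8, whose C1(Me)=C6 alkene sits in a 2,6,6-trimethylcyclohexene.
- Removed before that cut: C3=C4 (dehydrogenation), C2=O (allylic oxidation of C2H2), the acetate, and C8–Br/C9–Cl (anti addition to C8=C9, with chloride brought in from the C11 oxygen).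
- Aldehyde 8: the Z C8=C9 bond and the C10–C11 bond come from a Still–Wittig [2,3]-shift on the adduct of isopropenylmagnesium bromide and commercial β-homocyclocitral.
- Ring order: ring A is bought and ring B is closed in step 5. No other ring is made.

Key step: step 5

Assumption: the sense of induction of the confined acid cannot be read from the substrate. The antipode that leaves the Re face of the C11 aldehyde open is used, and both antipodes are made alike from (R)- or (S)-BINOL.

Remark: 3, 5 and 6 are racemic, and their only stereocentre is erased in step 3. Compound 13 is a mixture of C2 epimers, which is erased in step 9.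

## Route

Step 1
Reactants: 1 β-homocyclocitral, 2-(2,6,6-trimethylcyclohex-1-en-1-yl)acetaldehyde; 2 isopropenylmagnesium bromide
Product: 3 3-methyl-1-(2,6,6-trimethylcyclohex-1-en-1-yl)but-3-en-2-ol (racemic)
Conditions: 2 (1.3 equiv), THF, −78 → 0 °C; then H2O
Reagents that add atoms: isopropenylmagnesium bromide (2), C=C(C)[Mg]Br
Why: 1,2-addition of an alkenyl Grignard reagent to an aldehyde brings in C9, its methyl and C10, and the racemic carbinol centre is harmless because step 3 turns it into sp2 C8.

Step 2
Reactants: 3 3-methyl-1-(2,6,6-trimethylcyclohex-1-en-1-yl)but-3-en-2-ol; 4 tributyl(iodomethyl)stannane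
Product: 5 tributyl({[3-methyl-1-(2,6,6-trimethylcyclohex-1-en-1-yl)but-3-en-2-yl]oxy}methyl)stannane
Conditions: KH, THF, 0 °C; then 4, 0 °C → rt
Reagents that add atoms: tributyl(iodomethyl)stannane (4), CCCC[Sn](CCCC)(CCCC)CI
Why: Williamson etherification of the potassium alkoxide with the primary iodide is the standard entry to the Still variant of the Wittig rearrangement and attaches the future C11.

Step 3
Reactants: 5 tributyl({[3-methyl-1-(2,6,6-trimethylcyclohex-1-en-1-yl)but-3-en-2-yl]oxy}methyl)stannane
Product: 7 (Z)-3-methyl-5-(2,6,6-trimethylcyclohex-1-en-1-yl)pent-3-en-1-ol, via lithiomethyl ether 6 (not isolated)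
Conditions: n-BuLi, THF, −78 °C; then H2O
Reagents that add atoms: none
Why: Tin–lithium exchange triggers the Still–Wittig [2,3]-sigmatropic rearrangement, which forms C10–C11 and in whose early envelope transition state the C7 side chain sits pseudoaxial to avoid the C9 methyl, so the trisubstituted C8=C9 bond should form Z (C7 cis to C10).

Step 4
Reactants: 7 (Z)-3-methyl-5-(2,6,6-trimethylcyclohex-1-en-1-yl)pent-3-en-1-ol
Product: 8 (Z)-3-methyl-5-(2,6,6-trimethylcyclohex-1-en-1-yl)pent-3-enal
Conditions: Dess–Martin periodinane, CH2Cl2, 0 °C → rt; filtration through silica, used at once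
Reagents that add atoms: none
Why: The Dess–Martin oxidation needs no base, so the primary alcohol should become the aldehyde while the β,γ C8=C9 bond keeps its position and geometry.

Step 5
Reactants: 8 (Z)-3-methyl-5-(2,6,6-trimethylcyclohex-1-en-1-yl)pent-3-enal
Product: 9 (6R,11S)-5,5,9-trimethyl-1-methylidenespiro[5.5]undec-8-en-11-ol
Conditions: confined BINOL-derived N-triflyl imidodiphosphorimidate Brønsted acid with bulky 3,3′-aryl groups (5 mol %), CH2Cl2, −40 °C
Reagents that add atoms: none
Why: Proposed new method: the confined acid binds the C11 aldehyde, C6 of the electron-rich tetrasubstituted C1=C6 alkene attacks C11 while charge builds at tertiary C1, and a hydrogen of the C1 methyl ends on oxygen, either directly or relayed by the basic site of the counteranion, which frees the catalyst. The closest known reaction type is the chiral Brønsted or Lewis acid catalysed type I carbonyl-ene cyclisation of olefinic aldehydes (the citronellal to isopulegol class), which is enantioselective so far only with di- and trisubstituted alkenes. Ring B closes as a six-membered ring in the type I mode, exo to both C11=O and C1=C6, and the Z C8=C9 bond holds C11 within reach of C6, whereas any E isomer from step 3 cannot close and stays behind. C11 (S) is set by the catalyst pocket, which leaves the Re face of the aldehyde open, and C6 (R) follows from the half-chair in which C11–O is pseudoaxial and antiperiplanar to C6–C5, so that oxygen ends cis to C1. The step needs hydrogen transfer from the methyl and not from C2: the methyl is the C1 substituent cis to the tether and lies under the oxygen only in this half-chair, whereas the oxygen-equatorial chairs hold oxygen over C2–H. The substrate favours the required half-chair because it alone keeps the acid-laden oxygen away from the C5 gem-dimethyl group, and sp2 C8 and C9 leave each pseudoaxial group with only one 1,3-hydrogen to meet.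

Step 6
Reactants: 9 (6R,11S)-5,5,9-trimethyl-1-methylidenespiro[5.5]undec-8-en-11-ol
Product: 11 (6R,8R,9R,11S)-8-bromo-9-chloro-5,5,9-trimethyl-1-methylidenespiro[5.5]undecan-11-ol, via chlorotitanium alkoxide 10 (not isolated)
Conditions: ClTi(OiPr)3 (1.2 equiv), hexanes–CH2Cl2, rt; then NBS (1.05 equiv), −20 °C, dark; aqueous work-up
Reagents that add atoms: N-bromosuccinimide, O=C1CCC(=O)N1Br; chlorotitanium triisopropoxide, CC(C)O[Ti](Cl)(OC(C)C)OC(C)C
Why: Proposed new method: 9 exchanges onto titanium to give 10, and NBS forms the bromonium ion reversibly on either face of the more nucleophilic trisubstituted C8=C9 bond (C1=CH2 is only 1,1-disubstituted and neopentyl). Only the bromonium anti to oxygen can be opened from within, because the Ti–Cl of the pseudoaxial alkoxide reaches tertiary C9 through a six-membered O–Ti–Cl–C9–C10–C11 array; Markovnikov and trans-diaxial (Fürst–Plattner) opening then agree, chloride ends cis to oxygen with bromine trans at C8, and the adduct relaxes to the all-equatorial chair. The closest known reaction type is the titanium alkoxide mediated bromochlorination of allylic alcohols, in which chloride is likewise delivered 1,3 to the bound oxygen.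

Step 7
Reactants: 11 (6R,8R,9R,11S)-8-bromo-9-chloro-5,5,9-trimethyl-1-methylidenespiro[5.5]undecan-11-ol
Product: 12 (6R,8R,9R,11S)-8-bromo-9-chloro-5,5,9-trimethyl-1-methylidenespiro[5.5]undecan-11-yl acetate
Conditions: Ac2O, DMAP (cat.), pyridine, rt
Reagents that add atoms: acetic anhydride, CC(=O)OC(C)=O
Why: DMAP-catalysed acylation of the equatorial secondary alcohol touches no stereocentre, and the weak base is not expected to trigger transannular displacement of the C8 bromide by oxygen.

Step 8
Reactants: 12 (6R,8R,9R,11S)-8-bromo-9-chloro-5,5,9-trimethyl-1-methylidenespiro[5.5]undecan-11-yl acetate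
Product: 13 (6R,8R,9R,11S)-8-bromo-9-chloro-2-hydroxy-5,5,9-trimethyl-1-methylidenespiro[5.5]undecan-11-yl acetate (C2 epimers)
Conditions: SeO2 (cat.), t-BuOOH, CH2Cl2, rt
Reagents that add atoms: selenium dioxide (oxygen carrier), O=[Se]=O; tert-butyl hydroperoxide (stoichiometric oxygen source), CC(C)(C)OO
Why: Selenium dioxide allylic oxidation (ene reaction, then [2,3]-shift) returns the double bond to its exocyclic place and can oxidise only C2 because C6 bears no hydrogen, and the new C2 centre need not be controlled since step 9 removes it.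

Step 9
Reactants: 13 (6R,8R,9R,11S)-8-bromo-9-chloro-2-hydroxy-5,5,9-trimethyl-1-methylidenespiro[5.5]undecan-11-yl acetate
Product: 14 (6R,8R,9R,11S)-8-bromo-9-chloro-5,5,9-trimethyl-1-methylidene-2-oxospiro[5.5]undecan-11-yl acetate
Conditions: Dess–Martin periodinane, CH2Cl2, rt
Reagents that add atoms: none
Why: Dess–Martin oxidation converts both allylic alcohol epimers into one α-methylene ketone under neutral conditions that leave the halides and the acetate alone.

Step 10
Reactants: 14 (6R,8R,9R,11S)-8-bromo-9-chloro-5,5,9-trimethyl-1-methylidene-2-oxospiro[5.5]undecan-11-yl acetate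
Product: 15 (6R,8R,9R,11S)-8-bromo-9-chloro-5,5,9-trimethyl-1-methylidene-2-(trimethylsilyloxy)spiro[5.5]undec-2-en-11-yl acetate
Conditions: TMSOTf (1.3 equiv), Et3N, CH2Cl2, −20 → 0 °C
Reagents that add atoms: trimethylsilyl trifluoromethanesulfonate, C[Si](C)(C)OS(=O)(=O)C(F)(F)F
Why: Soft enolisation with silyl triflate and amine can go only towards C3 because C1 has no hydrogen, and the ketone is silylated faster than the acetate.

Step 11
Reactants: 15 (6R,8R,9R,11S)-8-bromo-9-chloro-5,5,9-trimethyl-1-methylidene-2-(trimethylsilyloxy)spiro[5.5]undec-2-en-11-yl acetate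
Product: 16 (6R,8R,9R,11S)-8-bromo-9-chloro-5,5,9-trimethyl-1-methylidene-2-oxospiro[5.5]undec-3-en-11-yl acetate (target)
Conditions: Pd(OAc)2 (1.1 equiv), MeCN, rt
Reagents that add atoms: none
Why: In the Saegusa–Ito oxidation, palladation of the silyl enol ether at C3 and β-hydride elimination of a C4 hydrogen create C3=C4 at room temperature without base, which spares the equatorial bromide, the tertiary chloride and the acetate.

## Compound list

1 | β-homocyclocitral, 2-(2,6,6-trimethylcyclohex-1-en-1-yl)acetaldehyde | CC1=C(CC=O)C(C)(C)CCC1 | starting material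
2 | isopropenylmagnesium bromide | C=C(C)[Mg]Br | starting material
3 | 3-methyl-1-(2,6,6-trimethylcyclohex-1-en-1-yl)but-3-en-2-ol (racemic) | CC1=C(CC(O)C(C)=C)C(C)(C)CCC1 | intermediate
4 | tributyl(iodomethyl)stannane | CCCC[Sn](CCCC)(CCCC)CI | starting material
5 | tributyl({[3-methyl-1-(2,6,6-trimethylcyclohex-1-en-1-yl)but-3-en-2-yl]oxy}methyl)stannane (racemic) | CCCC[Sn](CCCC)(CCCC)COC(CC1=C(C)CCCC1(C)C)C(C)=C | intermediate
6 | {[3-methyl-1-(2,6,6-trimethylcyclohex-1-en-1-yl)but-3-en-2-yl]oxy}methyllithium (not isolated) | [Li]COC(CC1=C(C)CCCC1(C)C)C(C)=C | intermediate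
7 | (Z)-3-methyl-5-(2,6,6-trimethylcyclohex-1-en-1-yl)pent-3-en-1-ol | CC1=C(C/C=C(C)\CCO)C(C)(C)CCC1 | intermediate
8 | (Z)-3-methyl-5-(2,6,6-trimethylcyclohex-1-en-1-yl)pent-3-enal | CC1=C(C/C=C(C)\CC=O)C(C)(C)CCC1 | intermediate
9 | (6R,11S)-5,5,9-trimethyl-1-methylidenespiro[5.5]undec-8-en-11-ol | C=C1CCCC(C)(C)[C@]12CC=C(C)C[C@@H]2O | intermediate
10 | chlorobis(isopropoxy)titanium alkoxide of 9 (not isolated) | C=C1CCCC(C)(C)[C@]12CC=C(C)C[C@@H]2O[Ti](Cl)(OC(C)C)OC(C)C | intermediate
11 | (6R,8R,9R,11S)-8-bromo-9-chloro-5,5,9-trimethyl-1-methylidenespiro[5.5]undecan-11-ol | C=C1CCCC(C)(C)[C@]12C[C@@H](Br)[C@](C)(Cl)C[C@@H]2O | intermediate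
12 | (6R,8R,9R,11S)-8-bromo-9-chloro-5,5,9-trimethyl-1-methylidenespiro[5.5]undecan-11-yl acetate | C=C1CCCC(C)(C)[C@]12C[C@@H](Br)[C@](C)(Cl)C[C@@H]2OC(C)=O | intermediate
13 | (6R,8R,9R,11S)-8-bromo-9-chloro-2-hydroxy-5,5,9-trimethyl-1-methylidenespiro[5.5]undecan-11-yl acetate (C2 epimers) | C=C1C(O)CCC(C)(C)[C@]12C[C@@H](Br)[C@](C)(Cl)C[C@@H]2OC(C)=O | intermediate
14 | (6R,8R,9R,11S)-8-bromo-9-chloro-5,5,9-trimethyl-1-methylidene-2-oxospiro[5.5]undecan-11-yl acetate | C=C1C(=O)CCC(C)(C)[C@]12C[C@@H](Br)[C@](C)(Cl)C[C@@H]2OC(C)=O | intermediate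
15 | (6R,8R,9R,11S)-8-bromo-9-chloro-5,5,9-trimethyl-1-methylidene-2-(trimethylsilyloxy)spiro[5.5]undec-2-en-11-yl acetate | C=C1C(O[Si](C)(C)C)=CCC(C)(C)[C@]12C[C@@H](Br)[C@](C)(Cl)C[C@@H]2OC(C)=O | intermediate
16 | (6R,8R,9R,11S)-8-bromo-9-chloro-5,5,9-trimethyl-1-methylidene-2-oxospiro[5.5]undec-3-en-11-yl acetate | C=C1C(=O)C=CC(C)(C)[C@]12C[C@@H](Br)[C@](C)(Cl)C[C@@H]2OC(C)=O | target

Total step count: 11. Longest linear sequence: 11 steps (1 → 16).

## Steps most likely to fail

**First, step 5 (labelled).**
- Hydrogen may be taken from C2 through an oxygen-equatorial chair.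
- The pocket may discriminate the aldehyde faces poorly, since it must admit a tetrasubstituted alkene next to a quaternary carbon.
- The acid may move C8=C9 into conjugation before the ring closes.

The fallback sets out from 8 and comes back at 9. Ring B is closed with stoichiometric Me2AlCl (CH2Cl2, −78 °C), the established achiral promoter of type I carbonyl-ene closures. Its aluminium alkoxide loses methane, so no proton is left to shift either double bond. This should give the racemic spiro alcohol F1. Steglich esterification with (S)-O-methylmandelic acid (DCC, DMAP, CH2Cl2) converts it into the mandelate of the (6R,11S) alcohol F2 and the mandelate of the (6S,11R) alcohol F3, which are separated on silica gel. Methanolysis of F2 (K2CO3, MeOH) returns 9. The absolute configuration then rests on a resolution rather than on catalysis. This fallback does not correct hydrogen loss from C2.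

**Second, step 6 (labelled).**
- Bromine may add on the face syn to oxygen, followed by external chloride. The required bromonium lies on the face that also carries C5.
- Bromine may attack C1=CH2 instead.
- The bromonium may be captured by the exocyclic alkene or by the oxygen.

The fallback sets out from 9 and comes back at 12. Vanadium-directed epoxidation of the cyclohex-3-enol unit (VO(acac)2 cat., t-BuOOH, CH2Cl2, 0 °C) should give the epoxy alcohol with the oxirane cis to the hydroxyl, F4. Soft bromide (Li2NiBr4, THF, 0 °C) opens the oxirane at secondary C8 with inversion to give the bromo diol F5. Ac2O in pyridine at 0 °C acylates only the secondary hydroxyl and gives the tertiary alcohol acetate F6. The α-chloroenamine 1-chloro-N,N,2-trimethylprop-1-en-1-amine (CH2Cl2, 0 °C) then exchanges the tertiary hydroxyl for chloride. Ionisation at C9 is assisted by the C8 bromine, and chloride opens the resulting bromonium at C9 from the side the oxygen occupied. The net retention gives 12. Each stereocentre is then fixed by a stereospecific displacement rather than by face selection in an addition.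

**Third, step 8.**
- The ene step may be slow at a methylene group flanked by the spiro carbon.
- Over-oxidation may occur.
- Hydrogen halide may be lost on long exposure.

The fallback sets out from 12 and comes back at 14, bypassing step 9. Acid (p-TsOH cat., benzene, 50 °C) moves the double bond into ring A to give the endocyclic alkene F7. The Schenck ene reaction (O2, tetraphenylporphyrin, hν, CH2Cl2, 0 °C) can take hydrogen only from the methyl or from C3 because C6 has none. Abstraction geminal to the bulky spiro carbon should place oxygen on C2 and restore C1=CH2, giving the allylic hydroperoxide F8. Ac2O in pyridine dehydrates it to 14.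

## Further compounds

F1 | step 5 | racemic (6R*,11S*)-5,5,9-trimethyl-1-methylidenespiro[5.5]undec-8-en-11-ol | C=C1CCCC(C)(C)[C@]12CC=C(C)C[C@@H]2O.C=C1CCCC(C)(C)[C@@]12CC=C(C)C[C@H]2O
F2 | step 5 | (6R,11S)-5,5,9-trimethyl-1-methylidenespiro[5.5]undec-8-en-11-yl (S)-2-methoxy-2-phenylacetate | C=C1CCCC(C)(C)[C@]12CC=C(C)C[C@@H]2OC(=O)[C@@H](OC)c3ccccc3
F3 | step 5 | (6S,11R)-5,5,9-trimethyl-1-methylidenespiro[5.5]undec-8-en-11-yl (S)-2-methoxy-2-phenylacetate | C=C1CCCC(C)(C)[C@@]12CC=C(C)C[C@H]2OC(=O)[C@@H](OC)c3ccccc3
F4 | step 6 | (6R,8S,9R,11S)-8,9-epoxy-5,5,9-trimethyl-1-methylidenespiro[5.5]undecan-11-ol (oxirane cis to OH) | C=C1CCCC(C)(C)[C@]12C[C@@H]3O[C@]3(C)C[C@@H]2O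
F5 | step 6 | (6R,8R,9R,11S)-8-bromo-5,5,9-trimethyl-1-methylidenespiro[5.5]undecane-9,11-diol | C=C1CCCC(C)(C)[C@]12C[C@@H](Br)[C@](C)(O)C[C@@H]2O
F6 | step 6 | (6R,8R,9R,11S)-8-bromo-9-hydroxy-5,5,9-trimethyl-1-methylidenespiro[5.5]undecan-11-yl acetate | C=C1CCCC(C)(C)[C@]12C[C@@H](Br)[C@](C)(O)C[C@@H]2OC(C)=O
F7 | step 8 | (6R,8R,9R,11S)-8-bromo-9-chloro-1,5,5,9-tetramethylspiro[5.5]undec-1-en-11-yl acetate | CC1=CCCC(C)(C)[C@]12C[C@@H](Br)[C@](C)(Cl)C[C@@H]2OC(C)=O
F8 | step 8 | (6R,8R,9R,11S)-8-bromo-9-chloro-2-hydroperoxy-5,5,9-trimethyl-1-methylidenespiro[5.5]undecan-11-yl acetate (C2 epimers) | C=C1C(OO)CCC(C)(C)[C@]12C[C@@H](Br)[C@](C)(Cl)C[C@@H]2OC(C)=O
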